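**Assumption:** 12, 21 and LDA solution are bought as such; atom labels C1–C15 follow germacrane numbering of the target (C1 furanone C=O, C2 =CH, C3 furanone C–O, C4 CHMe, C5 CH2, C6 CH–O, C7=C11 and C12 lactone, C8=C9 enol lactone, C10 quaternary C–O, C13 CH2OAc).

## Retrosynthetic overview

1. The γ-ylidene butenolide is the last ring: singlet-oxygen oxidation and dehydration of a macrocyclic furan, where the ring dictates the C8=C9 geometry; the C6 ester goes on before, the silyl ether comes off last.
2. The ten-membered ring is closed at C5–C6–C7 by a carbonylative coupling of a C5 zinc homoenolate, CO (which becomes C6) and a 3-iodofuran (C7). This makes the dissonant C3/C6 1,4-relationship; C6 is then set by CBS reduction.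
3. The iodofuran comes from a terminal alkyne by Sonogashira coupling with 2-bromoacrolein acetal and a Larock iodo-acetoxy cyclisation, which also installs the C13 acetate.
4. The 3(2H)-furanone comes from a Claisen condensation and cyclodehydration of an α-hydroxy methyl ketone (C10 from (R)-lactic acid by Seebach alkylation) with the Roche ester (C4).
5. Ring order: furanone, then furan, then ten-membered carbocycle, then butenolide.

## Route

Step 1
Reactants: 1 (R)-lactic acid
Product: 2 (2R,5R)-2-tert-butyl-5-methyl-1,3-dioxolan-4-one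
Conditions: t-BuCHO, TsOH (cat.), H2SO4 (cat.), pentane, reflux, Dean–Stark; crystallisation from pentane at −78 °C
Reagents that add atoms: pivalaldehyde CC(C)(C)C=O
Why: Acid-catalysed acetalisation (Seebach self-regeneration-of-stereocentres template); the cis acetal is the thermodynamic isomer and is purified by crystallisation, so the acetal centre is set by the lactate centre.

Step 2
Reactants: 2 (2R,5R)-2-tert-butyl-5-methyl-1,3-dioxolan-4-one; 3 3-bromo-1-(trimethylsilyl)prop-1-yne
Product: 5 (2R,5S)-2-tert-butyl-5-methyl-5-[3-(trimethylsilyl)prop-2-yn-1-yl]-1,3-dioxolan-4-one, via lithium enolate 4 (not isolated)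
Conditions: LDA (1.05 equiv), THF, −78 °C; 3 (1.3 equiv), −78 → −30 °C
Reagents that add atoms: none
Why: Seebach alkylation; the enolate is attacked anti to the tert-butyl group, so the propargyl unit replaces H with retention and sets C10 (S in the target).

Step 3
Reactants: 5 (2R,5S)-2-tert-butyl-5-methyl-5-[3-(trimethylsilyl)prop-2-yn-1-yl]-1,3-dioxolan-4-one
Product: 6 (3S)-3-hydroxy-3-methyl-6-(trimethylsilyl)hex-5-yn-2-one
Conditions: MeLi (1.1 equiv), THF, −78 °C; H2O (pH 7 buffer), −78 → 23 °C
Reagents that add atoms: methyllithium [Li]C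
Why: Acyl substitution on the acetal-lactone; the tetrahedral lithium hemiketal survives at −78 °C and collapses only on work-up with loss of pivalaldehyde, which prevents a second addition; C10 is untouched.

Step 4
Reactants: 7 methyl (S)-3-hydroxy-2-methylpropanoate
Product: 8 methyl (S)-3-(tert-butyldimethylsilyloxy)-2-methylpropanoate
Conditions: TBSCl (1.1 equiv), imidazole (1.5 equiv), CH2Cl2, 23 °C
Reagents that add atoms: tert-butyldimethylsilyl chloride CC(C)(C)[Si](C)(C)Cl
Why: Standard silylation of the primary alcohol; the stereocentre (C4 of the target) is not involved.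

Step 5
Reactants: 6 (3S)-3-hydroxy-3-methyl-6-(trimethylsilyl)hex-5-yn-2-one; 8 methyl (S)-3-(tert-butyldimethylsilyloxy)-2-methylpropanoate
Product: 11 (2S)-5-[(2S)-1-(tert-butyldimethylsilyloxy)propan-2-yl]-2-methyl-2-[3-(trimethylsilyl)prop-2-yn-1-yl]furan-3(2H)-one, via dilithio dianion 9 (not isolated), via hydroxy diketone 10 (not isolated)
Conditions: LDA (2.1 equiv), THF, −78 °C; 8 (1.0 equiv), −78 → −40 °C; LDA (1.0 equiv), → −20 °C; AcOH; then TsOH·H2O (0.1 equiv), CH2Cl2, 23 °C
Reagents that add atoms: none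
Why: Crossed Claisen condensation of the only enolisable position (the C2 methyl) with the ester, then acid-catalysed cyclodehydration of the α'-hydroxy-1,3-diketone (C10–OH onto C3) to the 3(2H)-furanone; C4 is protected as the diketonate and C10 is quaternary, so both centres are kept.

Step 6
Reactants: 11 (2S)-5-[(2S)-1-(tert-butyldimethylsilyloxy)propan-2-yl]-2-methyl-2-[3-(trimethylsilyl)prop-2-yn-1-yl]furan-3(2H)-one; 12 2-bromo-3,3-diethoxyprop-1-ene
Product: 14 (2S)-2-[4-(diethoxymethyl)pent-4-en-2-yn-1-yl]-5-[(2S)-1-hydroxypropan-2-yl]-2-methylfuran-3(2H)-one, via terminal alkyne 13 (not isolated)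
Conditions: TBAF (2.5 equiv), AcOH (2.5 equiv), THF, 0 → 23 °C; then Pd(PPh3)2Cl2 (5 mol %), CuI (10 mol %), i-Pr2NH (5 equiv), 12 (1.5 equiv), 40 °C
Reagents that add atoms: none
Why: Fluoride removes both silyl groups; Sonogashira coupling of the freed alkyne with the vinyl bromide makes the C7–C11 bond under conditions that do not touch the furanone or its stereocentres.

Step 7
Reactants: 14 (2S)-2-[4-(diethoxymethyl)pent-4-en-2-yn-1-yl]-5-[(2S)-1-hydroxypropan-2-yl]-2-methylfuran-3(2H)-one
Product: 16 {5-[((2S)-5-[(2S)-1-hydroxypropan-2-yl]-2-methyl-3-oxo-2,3-dihydrofuran-2-yl)methyl]-4-iodofuran-3-yl}methyl acetate, via enynal 15 (not isolated)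
Conditions: PPTS (0.1 equiv), acetone/H2O (20:1), 23 °C; concentrate below 25 °C; then I2 (1.5 equiv), NaOAc (4 equiv), AcOH (10 equiv), MeCN, 0 → 23 °C, dark; aq. Na2S2O3
Reagents that add atoms: water O; iodine II; sodium acetate CC(=O)[O-].[Na+]
Why: Acetal hydrolysis, then Larock electrophile-induced cyclisation of the 2-(1-alkynyl)-2-alkenal: iodonium activates the alkyne, the aldehyde oxygen closes the furan at C8 and acetate adds to the exocyclic methylene. This gives the C7 iodide and the C13 acetate regiospecifically; no stereocentre is formed.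

Step 8
Reactants: 16 {5-[((2S)-5-[(2S)-1-hydroxypropan-2-yl]-2-methyl-3-oxo-2,3-dihydrofuran-2-yl)methyl]-4-iodofuran-3-yl}methyl acetate
Product: 17 {4-iodo-5-[((2S)-5-[(2R)-1-iodopropan-2-yl]-2-methyl-3-oxo-2,3-dihydrofuran-2-yl)methyl]furan-3-yl}methyl acetate
Conditions: I2 (1.3 equiv), PPh3 (1.3 equiv), imidazole (2.5 equiv), CH2Cl2, 0 → 23 °C
Reagents that add atoms: iodine II
Why: Appel iodination of the primary alcohol; C4 is not a reacting centre (its descriptor changes only by priority).

Step 9
Reactants: 17 {4-iodo-5-[((2S)-5-[(2R)-1-iodopropan-2-yl]-2-methyl-3-oxo-2,3-dihydrofuran-2-yl)methyl]furan-3-yl}methyl acetate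
Product: 19 (4S,10S) furan-fused macrocyclic C6 ketone (ten-membered carbocycle C1–C10 bridged by the furanone oxygen between C3 and C10; C13 acetate), via alkylzinc iodide 18 (not isolated)
Conditions: Zn (4 equiv, activated with BrCH2CH2Br, Me3SiCl), DMF, 30 °C; filtered solution added over 12 h to Pd(PPh3)4 (10 mol %), CO (3 atm), THF, 50 °C, final 2 mM
Reagents that add atoms: carbon monoxide [C-]#[O+]
Why: Proposed new method: intramolecular carbonylative Negishi coupling of a zinc homoenolate. Zinc inserts into the alkyl C–I bond only, giving the β-zincio derivative of the C3 acyl-equivalent carbon of the vinylogous ester (nucleophilic C5); zerovalent palladium adds to the furyl iodide, CO inserts to the furoyl–palladium, and transmetalation plus reductive elimination close the ten-membered ring as the C6 ketone. This joins C5 to a carbonyl carbon and gives the C3/C6 1,4-dicarbonyl pattern; direct coupling without CO would need a nine-membered ring and is slower. Closest known reactions: carbonylative cross-coupling of ester-derived β-zincio (homoenolate) reagents with aryl iodides to 1,4-dicarbonyls, and carbonylative Stille macrocyclisation of a 3(2H)-furanone-containing macrocycle.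

Step 10
Reactants: 19 (4S,10S) furan-fused macrocyclic C6 ketone
Product: 20 (4S,6S,10S) furan-fused macrocyclic C6 alcohol
Conditions: (R)-2-methyl-CBS-oxazaborolidine (1.0 equiv), catecholborane (2.0 equiv), toluene, −78 → −40 °C; MeOH, aq. NaHCO3
Reagents that add atoms: none
Why: Corey–Bakshi–Shibata reduction; with the furyl group as the large substituent the (R)-oxazaborolidine gives the (6S) carbinol, and catecholborane at low temperature leaves the vinylogous ester and the acetate alone.

Step 11
Reactants: 21 4-methylfuran-2(5H)-one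
Product: 24 (2Z)-4-(tert-butyldimethylsilyloxy)-3-methylbut-2-enoic acid, via potassium carboxylate 22 (not isolated), via bis-silyl ester 23 (not isolated)
Conditions: KOH (1.0 equiv), MeOH/H2O, 23 °C; evaporate, dry; TBSCl (2.4 equiv), imidazole (5 equiv), DMF, 23 °C; then K2CO3 (0.3 equiv), MeOH/THF, 0 °C; citric acid to pH 5
Reagents that add atoms: potassium hydroxide [K+].[OH-]; tert-butyldimethylsilyl chloride CC(C)(C)[Si](C)(C)Cl
Why: Saponification opens the butenolide to the (Z)-hydroxy carboxylate (geometry fixed by the ring); bis-silylation and selective methanolysis of the silyl ester give the acid without relactonisation.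

Step 12
Reactants: 20 (4S,6S,10S) furan-fused macrocyclic C6 alcohol; 24 (2Z)-4-(tert-butyldimethylsilyloxy)-3-methylbut-2-enoic acid
Product: 26 (4S,6S,10S) furan-fused macrocyclic C6 (2Z)-4-silyloxy-3-methylbut-2-enoate, via mixed anhydride 25 (not isolated)
Conditions: 24 (1.5 equiv), 2,4,6-Cl3C6H2COCl (1.5 equiv), Et3N (3 equiv), toluene, 23 °C; then 20, DMAP (2 equiv), toluene, 23 °C
Reagents that add atoms: none
Why: Yamaguchi esterification acylates the hindered secondary alcohol with retention at C6; the β,β-disubstituted (Z)-enoate does not isomerise under DMAP.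

Step 13
Reactants: 26 (4S,6S,10S) furan-fused macrocyclic C6 (2Z)-4-silyloxy-3-methylbut-2-enoate
Product: 30 O-tert-butyldimethylsilyl ether of the target, via endoperoxide 27 (not isolated), via hydroxybutenolide 28 (not isolated), via hemiketal trifluoroacetate 29 (not isolated)
Conditions: O2, hν (visible), tetraphenylporphyrin (1 mol %), i-Pr2NEt (3 equiv), CH2Cl2, −78 °C; then (CF3CO)2O (1.5 equiv), pyridine (4 equiv), −78 → 0 °C
Reagents that add atoms: oxygen O=O
Why: [4+2] addition of singlet oxygen to the furan, then Kornblum–DeLaMare fragmentation at the only α-hydrogen (C12–H), gives the 8-hydroxy butenolide with C12 as the carbonyl. E1 loss of trifluoroacetate through the acyloxocarbenium and deprotonation at C9 give the enol lactone; C7 and C10 end up cis across C8=C9 because only that geometry fits the ten-membered ring. The cold, weakly basic medium avoids retro-oxa-Michael opening at C10.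

Step 14
Reactants: 30 O-tert-butyldimethylsilyl ether of the target
Product: 31 CNP0269057.1
Conditions: HF·pyridine, pyridine, THF, 0 °C
Reagents that add atoms: none
Why: Buffered fluoride desilylation of the primary allylic silyl ether; neutral, cold conditions keep the (Z)-γ-hydroxy enoate from lactonising and leave the acetate and enol lactone intact.

## Compound list

1 | (R)-lactic acid | C[C@@H](O)C(=O)O | starting material
2 | (2R,5R)-2-tert-butyl-5-methyl-1,3-dioxolan-4-one | C[C@H]1O[C@@H](C(C)(C)C)OC1=O | intermediate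
3 | 3-bromo-1-(trimethylsilyl)prop-1-yne | C[Si](C)(C)C#CCBr | starting material
4 | lithium enolate of 2 | CC1=C(O[Li])O[C@H](C(C)(C)C)O1 | intermediate
5 | (2R,5S)-2-tert-butyl-5-methyl-5-[3-(trimethylsilyl)prop-2-yn-1-yl]-1,3-dioxolan-4-one | C[Si](C)(C)C#CC[C@]1(C)O[C@@H](C(C)(C)C)OC1=O | intermediate
6 | (3S)-3-hydroxy-3-methyl-6-(trimethylsilyl)hex-5-yn-2-one | C[Si](C)(C)C#CC[C@](C)(O)C(C)=O | intermediate
7 | methyl (S)-3-hydroxy-2-methylpropanoate | COC(=O)[C@@H](C)CO | starting material
8 | methyl (S)-3-(tert-butyldimethylsilyloxy)-2-methylpropanoate | COC(=O)[C@@H](C)CO[Si](C)(C)C(C)(C)C | intermediate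
9 | dilithio alkoxide-enolate of 6 | C[Si](C)(C)C#CC[C@](C)(O[Li])C(=C)O[Li] | intermediate
10 | (2S,6S)-1-(tert-butyldimethylsilyloxy)-6-hydroxy-2,6-dimethyl-9-(trimethylsilyl)non-8-yne-3,5-dione | C[Si](C)(C)C#CC[C@](C)(O)C(=O)CC(=O)[C@@H](C)CO[Si](C)(C)C(C)(C)C | intermediate
11 | (2S)-5-[(2S)-1-(tert-butyldimethylsilyloxy)propan-2-yl]-2-methyl-2-[3-(trimethylsilyl)prop-2-yn-1-yl]furan-3(2H)-one | C[Si](C)(C)C#CC[C@]1(C)OC(=CC1=O)[C@@H](C)CO[Si](C)(C)C(C)(C)C | intermediate
12 | 2-bromo-3,3-diethoxyprop-1-ene (2-bromoacrolein diethyl acetal) | C=C(Br)C(OCC)OCC | starting material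
13 | (2S)-5-[(2S)-1-hydroxypropan-2-yl]-2-methyl-2-(prop-2-yn-1-yl)furan-3(2H)-one | C#CC[C@]1(C)OC(=CC1=O)[C@@H](C)CO | intermediate
14 | (2S)-2-[4-(diethoxymethyl)pent-4-en-2-yn-1-yl]-5-[(2S)-1-hydroxypropan-2-yl]-2-methylfuran-3(2H)-one | CCOC(OCC)C(=C)C#CC[C@]1(C)OC(=CC1=O)[C@@H](C)CO | intermediate
15 | 5-[(2S)-5-[(2S)-1-hydroxypropan-2-yl]-2-methyl-3-oxo-2,3-dihydrofuran-2-yl]-2-methylidenepent-3-ynal | O=CC(=C)C#CC[C@]1(C)OC(=CC1=O)[C@@H](C)CO | intermediate
16 | {5-[((2S)-5-[(2S)-1-hydroxypropan-2-yl]-2-methyl-3-oxo-2,3-dihydrofuran-2-yl)methyl]-4-iodofuran-3-yl}methyl acetate | CC(=O)OCc1coc(C[C@]2(C)OC(=CC2=O)[C@@H](C)CO)c1I | intermediate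
17 | {4-iodo-5-[((2S)-5-[(2R)-1-iodopropan-2-yl]-2-methyl-3-oxo-2,3-dihydrofuran-2-yl)methyl]furan-3-yl}methyl acetate | CC(=O)OCc1coc(C[C@]2(C)OC(=CC2=O)[C@@H](C)CI)c1I | intermediate
18 | alkylzinc iodide from 17 (C5–ZnI) | CC(=O)OCc1coc(C[C@]2(C)OC(=CC2=O)[C@@H](C)C[Zn]I)c1I | intermediate
19 | (4S,10S) furan-fused macrocyclic C6 ketone | CC(=O)OCc1coc2C[C@]3(C)OC(=CC3=O)[C@@H](C)CC(=O)c12 | intermediate
20 | (4S,6S,10S) furan-fused macrocyclic C6 alcohol | CC(=O)OCc1coc2C[C@]3(C)OC(=CC3=O)[C@@H](C)C[C@H](O)c12 | intermediate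
21 | 4-methylfuran-2(5H)-one | CC1=CC(=O)OC1 | starting material
22 | potassium (2Z)-4-hydroxy-3-methylbut-2-enoate | [K+].[O-]C(=O)/C=C(/C)CO | intermediate
23 | tert-butyldimethylsilyl (2Z)-4-(tert-butyldimethylsilyloxy)-3-methylbut-2-enoate | CC(C)(C)[Si](C)(C)OC(=O)/C=C(/C)CO[Si](C)(C)C(C)(C)C | intermediate
24 | (2Z)-4-(tert-butyldimethylsilyloxy)-3-methylbut-2-enoic acid | OC(=O)/C=C(/C)CO[Si](C)(C)C(C)(C)C | intermediate
25 | mixed anhydride of 24 with 2,4,6-trichlorobenzoic acid | O=C(OC(=O)/C=C(/C)CO[Si](C)(C)C(C)(C)C)c1c(Cl)cc(Cl)cc1Cl | intermediate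
26 | (4S,6S,10S) furan-fused macrocyclic C6 (2Z)-4-silyloxy-3-methylbut-2-enoate | CC(=O)OCc1coc2C[C@]3(C)OC(=CC3=O)[C@@H](C)C[C@H](OC(=O)/C=C(/C)CO[Si](C)(C)C(C)(C)C)c12 | intermediate
27 | furan 8,12-endoperoxide of 26 | CC(=O)OCC1=C2C4(C[C@]3(C)OC(=CC3=O)[C@@H](C)C[C@@H]2OC(=O)/C=C(/C)CO[Si](C)(C)C(C)(C)C)OOC1O4 | intermediate
28 | 8-hydroxy butenolide (C12 lactone carbonyl) | CC(=O)OCC1=C2C(O)(C[C@]3(C)OC(=CC3=O)[C@@H](C)C[C@@H]2OC(=O)/C=C(/C)CO[Si](C)(C)C(C)(C)C)OC1=O | intermediate
29 | 8-trifluoroacetoxy butenolide | CC(=O)OCC1=C2C(OC(=O)C(F)(F)F)(C[C@]3(C)OC(=CC3=O)[C@@H](C)C[C@@H]2OC(=O)/C=C(/C)CO[Si](C)(C)C(C)(C)C)OC1=O | intermediate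
30 | O-tert-butyldimethylsilyl ether of the target | CC(=O)OCC1=C2/C(=C\[C@]3(C)OC(=CC3=O)[C@@H](C)C[C@@H]2OC(=O)/C=C(/C)CO[Si](C)(C)C(C)(C)C)OC1=O | intermediate
31 | CNP0269057.1 | CC(=O)OCC1=C2/C(=C\[C@]3(C)OC(=CC3=O)[C@@H](C)C[C@@H]2OC(=O)/C=C(/C)CO)OC1=O | target

## Step count and risks

Total step count: 14. Longest linear sequence: 12 steps (1, 2, 3, 5, 6, 7, 8, 9, 10, 12, 13, 14).

Steps most likely to fail:

- **Step 9 (carbonylative ring closure).** A ten-membered ring is formed by an unprecedented intramolecular version of the reaction; oligomers or direct alkyl–aryl coupling may win. The fallback sets out from 16 and comes back at 20. Formylation of the furyl iodide with Pd(PPh3)4, CO and Bu3SnH gives the formyl furan alcohol F1. I2, PPh3 and imidazole then give the iodo aldehyde F2. CrCl2 with catalytic cobalt phthalocyanine in DMF at high dilution adds the C5 alkylchromium to the C6 aldehyde and closes the ring directly at the alcohol oxidation level, giving 20. A 6R product would be handled as in the third fallback.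

- **Step 7 (iodo-acetoxy cyclisation).** The 2-alkynyl acrolein 15 is a very reactive acceptor, and an aldehyde with an unsubstituted methylene is at the edge of the known scope. The fallback sets out from 11 and comes back at 16. Desilylation with TBAF and Sonogashira coupling with 2-bromoallyl acetate give the enyne acetate F3. Dimethyldioxirane epoxidises the 1,1-disubstituted alkene to the alkynyl oxirane F4. N-iodosuccinimide with catalytic AuCl3 in CH2Cl2/MeOH then gives the same 3-iodofuran 16 by iodo-cycloisomerisation of the alkynyl oxirane.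

- **Step 10 (C6 configuration).** The macrocycle may override the CBS reagent. The fallback sets out from 19 and comes back at 26. Luche reduction (NaBH4, CeCl3·7H2O, MeOH, −78 °C) under substrate control is taken to the (6R) alcohol F5. Mitsunobu esterification with 24 (PPh3, diisopropyl azodicarboxylate, toluene, 0 °C) then gives 26 with inversion at C6.

## Further compounds

F1 | step 9 | {4-formyl-5-[((2S)-5-[(2S)-1-hydroxypropan-2-yl]-2-methyl-3-oxo-2,3-dihydrofuran-2-yl)methyl]furan-3-yl}methyl acetate | CC(=O)OCc1coc(C[C@]2(C)OC(=CC2=O)[C@@H](C)CO)c1C=O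
F2 | step 9 | {4-formyl-5-[((2S)-5-[(2R)-1-iodopropan-2-yl]-2-methyl-3-oxo-2,3-dihydrofuran-2-yl)methyl]furan-3-yl}methyl acetate | CC(=O)OCc1coc(C[C@]2(C)OC(=CC2=O)[C@@H](C)CI)c1C=O
F3 | step 7 | 5-[(2S)-5-[(2S)-1-hydroxypropan-2-yl]-2-methyl-3-oxo-2,3-dihydrofuran-2-yl]-2-methylidenepent-3-yn-1-yl acetate | CC(=O)OCC(=C)C#CC[C@]1(C)OC(=CC1=O)[C@@H](C)CO
F4 | step 7 | {2-[3-((2S)-5-[(2S)-1-hydroxypropan-2-yl]-2-methyl-3-oxo-2,3-dihydrofuran-2-yl)prop-1-yn-1-yl]oxiran-2-yl}methyl acetate | CC(=O)OCC1(CO1)C#CC[C@]2(C)OC(=CC2=O)[C@@H](C)CO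
F5 | step 10 | (4S,6R,10S) furan-fused macrocyclic C6 alcohol | CC(=O)OCc1coc2C[C@]3(C)OC(=CC3=O)[C@@H](C)C[C@@H](O)c12
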